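The elm run is Friday's neighbour: it has the same starting material and partner, and 0.55 mM of initiator against Friday's 0.60 mM. Its readings stop at 8.00 min with 47.4% of the starting material read as left, whereas Friday's flask runs to 15 min, so I have to reckon how far that loss goes on.

| flask | starting material | partner | initiator | remark | time |
|---|---|---|---|---|---|
| alder | 32 mM | 35.2 mM | 0.0087 mM | run made earlier |  |
| maple | 32 mM | 35.2 mM | 0.072 mM | run made earlier |  |
| elm | 32 mM | 35.2 mM | 0.55 mM | run made earlier |  |
| Wednesday's | 32 mM | 35.2 mM | 0.0080 mM |  | 15 min |
| Saturday's | 32 mM | 35.2 mM | 0.025 mM |  | 15 min |
| Monday's | 32 mM | 35.2 mM | 0.080 mM |  | 15 min |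
| Sunday's | 32 mM | 35.2 mM | 0.20 mM |  | 15 min |
| Friday's | 32 mM | 35.2 mM | 0.60 mM |  | 15 min |

- alder (time / min: target / %, starting material / %): 0.667: 2.9, 99.6; 2.00: 1.3, 98.4; 4.00: 3.7, 94.3; 5.00: 4.6, 92.0; 8.00: 6.7, 89.5
- maple (time / min: target / %, starting material / %): 1.50: 5.2, 93.1; 3.00: 9.1, 92.2; 5.00: 11.7, 85.4; 6.00: 13.8, 81.5; 8.00: 18.2, 76.7
- elm (time / min: target / %, starting material / %): 1.50: 13.8, 86.9; 3.00: 20.9, 76.5; 5.00: 33.5, 62.8; 6.00: 36.4, 57.6; 8.00: 43.8, 47.4

(standard deviation of a reading: 1 percentage point)

- a species is counted by the starting material in it: one ended chains counts as two
- amounts and yields of target count crystals too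
- given per volume of solution although it is solid: crystals
- steps under discussion: target -> over-reaction product; crystals <-> target; starting material + second chain carrier -> by-product + first chain carrier; initiator -> 2 initiating radical; starting material + initiating radical -> capped initiator + first chain carrier; partner + first chain carrier -> target + second chain carrier; partner -> decomposed reagent; 2 first chain carrier -> ended chains
- "hardly changes" means that all values lie within two and a half points (for a concentration: within two and a half percent of the largest)

- amount of target at the end, in percent of the starting material charged for Wednesday's, Saturday's, Monday's, Sunday's, Friday's, in this order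
- how the row runs (falls, then rises / rises all the way / rises, then falls / falls all the way / hardly changes)

I read each run by k, the pseudo-first-order loss constant of starting material, from its last reading:

k_elm = ln(charge/left)/t = 0.0933 /min

k_maple = 0.0332 /min

I carry k_elm, the loss constant of the elm run, to the new flasks. The zero of my scale is the case where two first chain carriers end each other, so that k follows the square root of the initiator c, an exponent of 0.5. Between maple and elm the readings give an exponent of 0.509, so I use

k = k_elm · sqrt(c/c_elm)

For Friday's flask the root raises k by a factor of 1.04, while the time grows by a factor of 1.88. If k holds past the last reading, I expect Friday's flask to end well below the last elm reading of starting material, because the longer time counts for more than the small change in k: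

k_Friday = 0.0975 /min, starting material left = 23.2%

Of the starting material gone at the last elm reading, 83.3% stands as target. If that share holds, Friday's ends at 64.0% target. The alder share, read the same way, is 63.8%, which puts Wednesday's at 9.91%. I expect a row that rises all the way, with Friday's value above Wednesday's.

The forecast reads 11%, 19%, 30%, 41%, 54%, rises all the way, adding "A maximum within the row seems unlikely", and its Friday's value lies lower than mine.

The flasks give 7.80%, 15.2%, 28.6%, 43.1%, 62.5%: the row rises all the way.

    target → over-reaction product (k = 0.00150 /s)
    crystals ⇌ target, rate k2*(cs2 - [target]) while solid is left; crystals form when [target] > cs2 (solubility = 2.50 mM, k = 0.0197 /s)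
    starting material + second chain carrier → by-product + first chain carrier (k = 1.14 × 10⁷ /M/s)
    initiator → 2 initiating radical (k = 2.28 × 10⁻⁶ /s)
    starting material + initiating radical → capped initiator + first chain carrier (k = 2.03 × 10⁷ /M/s)
    partner + first chain carrier → target + second chain carrier (k = 6.98 × 10⁵ /M/s)
    partner → decomposed reagent (k = 1.60 × 10⁻⁴ /s)
    2 first chain carrier → ended chains (k = 3.00 × 10⁸ /M/s)

In Friday's flask, starting material reacts with second chain carrier up to 15 min, with 99.8% of the initiator still unbound at the end, and 23.2% of the starting material is left where k_elm gave me 23.2%. In percent of the starting material charged, Friday's flask ends with 62.5% target, 53.3% of it as crystals, and 14.3% over-reaction product. On Sunday's flask the same constant gives k = 0.0563 /min and 43.0% of the starting material left, and that flask holds 44.3%.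

All runs come from a simulation for an exercise; scatter was added.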